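## Structural features

The target is a C15 cage built on the cyclobutane C4–C5–C11–C10, whose two diagonals are bridged on opposite faces. C4 and C11 are spanned by the enone C1(=O)–C2=C3(CH3), which gives a bicyclo[3.1.1]hept-3-en-2-one. C5 and C10 are spanned by C6(CH3)2–C7–C8–C9, which gives the seven-membered ring C5–C6–C7–C8–C9–C10–C11. The four cyclobutane carbons are contiguous stereocentres whose relative configuration is dictated by the cage (C1 and C3 on one face, C6 and C9 on the other). C10 is quaternary and faces the second quaternary carbon C6 across C5, and the carbinol carbons C7 (isovalerate) and C9 (senecioate) are both neopentylic and trans to each other across C8. Fragile elements are the conjugated senecioate (deconjugation, Michael addition), every β-oxygenated ketone met on the way (elimination, retro-aldol), the strained four-membered ring when it carries 1,3-related carbonyl groups, and the enone under strong acid. A plane through C5, C10 and the C6–C9 bridge exchanges C4 with C11, so the cage is chiral only because the two ends of the enone differ (C1 carbonyl, C3 methyl); an intermediate with identical groups at C1 and C3 would be achiral. The real difficulty is the fully substituted cyclobutane with the non-epimerisable centres C5 and C10 correctly related, followed by placing two different acyl groups on two hindered secondary alcohols. The key step uses the fact that C11 carries a carboxyl-level carbon (C1) and C5 a neopentyl-type carbon (C6), with C10 and C4 between them: this is the α,α′-pattern of a pyrrolidine made from a glycinate imine and an oxo-enoate, so the C5–C11 bond can be the bond that remains when the ring nitrogen is excised.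

## Logic of the disconnections

**29 ⇒ 27 + 28.** The C7 O–acyl bond is cut. It is the easiest bond to form last and leaves the unsaturated ester untouched. The gain is a monoester with one free hydroxyl. The forward step must acylate a neopentylic secondary alcohol without acyl migration from O9.

**27 ⇒ 25 + 26.** The C9 O–acyl bond and the C7–H bond are cut together (1,3-anti diol monoester retron). One operation then sets C7 from C9 and distinguishes the two oxygens. The gain is loss of one stereocentre and one ester, leaving a β-hydroxy ketone. The forward step needs hydride transfer from the hemiacetal of an enal to a hindered ketone with anti selectivity and without retro-aldol opening of 25.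

**25 ⇒ 23 (through 24).** The C9–O bond is cut, because an oxygen β to the C7 ketone is a conjugate-addition retron. The gain is removal of the last stereocentre outside the cyclobutane. The forward step must choose one face of C9 by catalyst control and must prefer the C8=C9 enone over the C2=C3 enone.

**23 ⇒ 22.** The C8=C9 bond is cut (aldol condensation retron), which opens the seven-membered ring. The gain is a bicyclic keto aldehyde with a single enolisable position (C8) and a non-enolisable aldehyde (C9). The forward step is a seven-membered closure, helped by the cis-diaxial placement of C6 and C9 on the cage.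

**22 ⇒ 21 ⇒ 20 ⇒ 19.** No skeletal bond is cut. The C9 aldehyde is traced to the ester and the C7 ketone to a vinyl group (C7–O bond). The ester and the alkene are inert spectators during everything earlier. The price is one exhaustive reduction and one reoxidation, and the C7 ketone must appear only after the enone is closed.

**19 ⇒ 18 ⇒ 15 + 16, 15 ⇒ 14.** The C2=C3 bond and then the C1–C2 bond are cut. C2 arrives on a phosphonate, so C1 and C3 never carry the same group and the absolute configuration is kept. The gain is a monocyclic cyclobutane. The forward steps need C1 and C3 cis across the ring and acylation conditions that leave the C3 ketone alone.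

**14 ⇒ 12 (through 13).** No bond is cut; C4 and C11 are inverted. Both are α to carbonyl groups and both prefer to be trans to the tert-alkyl group on C5. The forward step must avoid Claisen-type closures of the acetyl enolate.

**12 ⇒ 10 (through 11).** The C5–C11 bond is cut and a nitrogen is inserted between the two carbons. This turns the strained, fully substituted four-membered ring into a five-membered heterocycle that a cycloaddition can assemble. The forward step must expel N2 and couple the two carbons with retention at C5.

**10 ⇒ 9 + 4.** The C10–C11 and C4–C5 bonds are cut ((3+2) retron). Three simple pieces result. The forward step must join the glycinate carbon to the substituted alkene carbon C10 and place the C10 ester cis to the C5 substituent.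

**4 ⇒ 3 ⇒ 1 + 2; 9 ⇒ 7 + 8, 8 ⇒ 6 ⇒ 5.** The C4=C10 bond (carbonyl olefination, then geometric isomerisation) and the C5=N bond (condensation) are cut, and the aldehyde is traced to the acid. All four ends are commercial.

## Other disconnections considered

**Alternative 1:** The cut is at C4–C5 and C1–C11 of the norbornene A1, a constitutional isomer of the cage in which C10 is still bonded to C1. Forward, the tethered nitroalkene A2 would close by an intramolecular Diels–Alder reaction to A1. The nitro group would then be turned into a leaving group, and C10 would shift from C1 to C11 as the bridgehead silyl ether collapses to the C1 ketone.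
- In its favour: one thermal step forms two C–C bonds, the six- and the seven-membered ring and four stereocentres, all relayed from C10 through the tether. The enone would emerge directly from the shift. On these points it is better than the chosen plan, which spends five steps on the seven-membered ring and three on the enone.
- Against it: the cyclobutane is not made in the key step. The later shift converts a norbornane into the more strained bicyclo[3.1.1]heptane and has to compete with hydride or C6 migration from C5. The nitro group first needs reduction and diazotisation (Tiffeneau–Demjanov-type).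
- Against it: C7 arrives as an unactivated methylene next to quaternary C6, with no handle for the C7 oxygen. Enantiopure A2, with adjacent stereocentres C9 and C10 on a 5,5-disubstituted silyloxycyclopentadiene, is itself a long synthesis.
- Structure check: C9 of A1 must have the configuration written in the block at the end; its epimer would lead to 9-epi-29.
- Comparison: on mechanism the pericyclic key step is more predictable than a biradical collapse (better), but the cationic shift after it is less predictable than anything in the chosen route. On structure the chosen plan holds the cyclobutane with correct C5 and C10 directly after its key step. On step economy the alternative is at best equal once C7 oxidation and the route to A2 are counted.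

**Alternative 2:** The cut is the C2=C3 bond of A3, leading back to the meso diketone A4. Forward, a chiral primary amine with an acid cocatalyst would convert the acetyl group on C11 into an enamine, which adds to the acetyl group on C4; dehydration gives A3.
- In its favour: it uses the hidden mirror plane. The absolute configuration of all four cage centres would be fixed in one catalytic step from an achiral precursor. The enone costs one step instead of three (better). The bond formed and the strain overcome are the same as in step 10 (equal). There is no stoichiometric oxidant and no radical (better).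
- Against it: the hard problem, a cyclobutane already bridged by the seven-membered ring, is moved into the synthesis of A4 and is not solved by this step. The enantio-determining aldol addition is reversible, and dehydration to a bridged enone may be slow, so the selectivity could erode. C9 is a methylene in A3, so the C9 oxygen would need dehydrogenation next to the C7 ketone and then the same conjugate borylation as step 15; the chosen route gets the C8=C9 enone directly.
- Comparison: the end-game is equal. The alternative depends on the very C1/C3 equivalence that the chosen route must avoid. Step economy is better for the enone, worse for C9, and open for A4.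

**Alternative 3:** The cut is at C5–C6 and C9–C10 of A5, leading back to the dibromocyclobutanone A6 and the bis(silyloxy)diene A7. Forward, reductive ionisation of A6 (zinc–copper couple or Fe2(CO)9) would give a 2-oxidocyclobutenyl cation that adds A7 in a (4+3) cycloaddition.
- In its favour: the seven-membered ring, quaternary C6 and both oxygens, already differentiated (C7 enol silane, C9 silyl ether), would come in one step. That is better than the five steps of the chosen plan for this ring, and it leads to the same 1,3-anti end-game.
- Against it: an oxyallyl cation held in a four-membered ring is highly strained and is expected to prefer Favorskii-type closure or proton loss. The dimethylated diene terminus slows bonding at C6 and invites stepwise side paths. Regiochemistry (C10 with C9, not with C6), the C9 configuration and the face relative to C11 are all uncontrolled. Afterwards the C4 ketone has to become C4–H carrying C3, and C1 has to be oxidised, before the enone can be built.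
- Comparison: structurally the two plans are complementary; this one makes early the ring that the chosen route makes late, and vice versa. Both key steps carry real risk, but nitrogen deletion has direct precedent on cycloadduct pyrrolidines, while this cycloaddition has no close one. Step economy is better up to the key step and worse after it.

Key step: step 6

Assumption: the facial sense of QUINAP in step 5 and of the bisphosphine in step 15 is not assigned in advance; the enantiomer of each ligand that gives the drawn product is used.

Design notes (atom numbers C1–C11 as in the first section):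
- Pyrrolidine 10 is kept all-cis, but C4 is a non-controlling centre; either C4 epimer serves, because C4 is inverted in step 7.
- C11 is inverted at the diester stage, because a β-ketophosphonate deprotonated at C2 no longer enolises toward C11.
- The tert-butyl ester stays on C1 through step 7 because it resists Claisen attack by the acetyl enolate. That closure would give a dione with a mirror plane through C5 and C10 and erase the absolute configuration.
- The ketophosphonate is made by soft enolisation, since a lithiated methylphosphonate would attack the free C3 ketone.

## Route

Step 1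
Reactants: 1 methyl pyruvate; 2 1-(triphenylphosphoranylidene)propan-2-one
Product: 3 methyl (E)-2-methyl-4-oxopent-2-enoate
Conditions: CH2Cl2, rt → 40 °C
Reagents that add atoms: none
Why: Wittig olefination of an activated α-keto ester with a stabilised acyl ylide should give mainly the E alkene (ester and acetyl trans); any Z isomer formed is already 4 and is kept.

Step 2
Reactants: 3 methyl (E)-2-methyl-4-oxopent-2-enoate
Product: 4 methyl (Z)-2-methyl-4-oxopent-2-enoate
Conditions: thioxanthen-9-one (5 mol%), hν (365 nm), MeCN, rt; chromatography, E isomer recycled
Reagents that add atoms: none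
Why: Triplet-sensitised photochemical E→Z isomerisation of an ene-dicarbonyl; the less conjugated Z isomer is the poorer triplet acceptor and should accumulate at the photostationary state.

Step 3
Reactants: 5 2,2-dimethylbut-3-enoic acid
Product: 6 2,2-dimethylbut-3-en-1-ol
Conditions: LiAlH4, Et2O, 0 °C → rt; aq. NaOH work-up
Reagents that add atoms: none
Why: Hydride reduction of a carboxylic acid to the primary alcohol; the isolated terminal alkene is inert.

Step 4
Reactants: 6 2,2-dimethylbut-3-en-1-ol; 7 tert-butyl glycinate
Product: 9 tert-butyl (E)-N-(2,2-dimethylbut-3-en-1-ylidene)glycinate, via 2,2-dimethylbut-3-enal 8 (not isolated)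
Conditions: (COCl)2, DMSO, CH2Cl2, −78 °C; Et3N, −78 → 0 °C; aq. wash, solution dried; then 7, MgSO4, CH2Cl2, rt
Reagents that add atoms: none
Why: Swern oxidation gives the volatile aldehyde, which is kept in solution and condensed with the amine to the E aldimine; with no α-hydrogen the aldehyde can neither self-condense nor give an enamine tautomer.

Step 5
Reactants: 9 tert-butyl (E)-N-(2,2-dimethylbut-3-en-1-ylidene)glycinate; 4 methyl (Z)-2-methyl-4-oxopent-2-enoate
Product: 10 2-tert-butyl 3-methyl (2S,3R,4S,5R)-4-acetyl-3-methyl-5-(2-methylbut-3-en-2-yl)pyrrolidine-2,3-dicarboxylate (all-cis: both esters, the acetyl group and the C5 substituent on one face)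
Conditions: AgOAc (5 mol%), QUINAP (5.5 mol%, enantiomer giving (2S,3R,4S,5R)-10), iPr2NEt (10 mol%), THF, −20 °C → rt
Reagents that add atoms: none
Why: Catalytic asymmetric (3+2) cycloaddition of the N,O-chelated silver azomethine ylide: the nucleophilic glycinate carbon C11 bonds to C10 (β to the ketone, largest acceptor coefficient) and the bulky imine carbon C5 to the unsubstituted C4. Endo approach to the Z alkene places the C10 ester cis to the C5 substituent, and the chiral phosphine selects the ylide face, which fixes C5 and C10 absolutely.

Step 6
Reactants: 10 all-cis pyrrolidine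
Product: 12 1-tert-butyl 2-methyl 3-acetyl-2-methyl-4-(2-methylbut-3-en-2-yl)cyclobutane-1,2-dicarboxylate (all-cis; C5 and C10 as in 29), via 1,1-diazene 11 (not isolated)
Conditions: PhI(OAc)2 (2.5 equiv), H2NCO2NH4 (8 equiv), CF3CH2OH (0.05 M), 80 °C
Reagents that add atoms: none
Why: PhI(OAc)2 and ammonia released from the carbamate form an iodonitrene that aminates the ring nitrogen electrophilically, and loss of iodobenzene gives the 1,1-diazene 11. The C11–N bond, weakened by the ester, breaks first, the diazenyl radical left on C5 loses N2 at once, and a singlet 1,4-biradical (C11 and C5) results. The closest known reaction type is the contraction of cycloadduct-derived pyrrolidines to cyclobutanes by nitrogen deletion through 1,1-diazenes. The four-membered ring closes by intramolecular radical–radical coupling of this biradical (C5–C11), not by a polar cyclisation. No new stereocentre is made: C5 and C11 are retained because the singlet biradical collapses faster than rotation about C4–C5 or C10–C11, and C4 and C10 are not touched. The selectivity needed is coupling in preference to β-scission of C4–C10 and to 1,2-vinyl shift of the homoallylic C5 radical; the short lifetime of the singlet pair and the cisoid geometry inherited from the ring should secure it. PhI(OAc)2 is preferred to PhI(OH)OTs so that the enolisable ketone is not oxidised at its α-carbon. Only the configuration at C5 has to survive, since C11 is inverted in the next step.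

Step 7
Reactants: 12 all-cis cyclobutane
Product: 14 1-tert-butyl 2-methyl 3-acetyl-2-methyl-4-(2-methylbut-3-en-2-yl)cyclobutane-1,2-dicarboxylate, C4,C11-diepimer of 12 (tert-butyl ester and acetyl on one face, methyl ester and C5 substituent on the other), via C4-epimeric cyclobutane 13 (not isolated)
Conditions: DBU (1 equiv), THF, rt; then KOtBu (0.3 equiv), tBuOH, rt; AcOH quench
Reagents that add atoms: none
Why: Thermodynamic epimerisation through enolates: the amidine first inverts the ketone α-carbon C4, which takes the acetyl group away from the cis C9 ester, and the alkoxide then equilibrates the ester α-carbon C11, so that both carbonyl groups end trans to the tert-alkyl group on C5. C5 and C10 have no acidic hydrogen, the tert-butyl ester resists Claisen attack, and retro-Michael ring opening is slow because the ring σ-bonds lie near the nodal plane of the exocyclic enolates.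

Step 8
Reactants: 14 epimerised cyclobutane
Product: 15 3-acetyl-2-(methoxycarbonyl)-2-methyl-4-(2-methylbut-3-en-2-yl)cyclobutane-1-carboxylic acid (configuration of 14)
Conditions: CF3CO2H/CH2Cl2 (1:3), 0 °C → rt
Reagents that add atoms: none
Why: Acidolysis of the tert-butyl ester with loss of isobutene; the neopentylic methyl ester, the ketone and the alkene are not affected.

Step 9
Reactants: 15 cyclobutanecarboxylic acid; 16 (diethoxyphosphoryl)acetic acid
Product: 18 methyl 3-acetyl-1-[2-(diethoxyphosphoryl)acetyl]-... cyclobutane β-ketophosphonate (C1 now a ketone bearing C2H2P(O)(OEt)2; configuration of 14), via acid chloride 17 (not isolated)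
Conditions: (COCl)2, DMF (cat.), CH2Cl2, 0 °C → rt; then 16, MgCl2, Et3N, MeCN, 0 °C → rt; aq. HCl
Reagents that add atoms: none
Why: Decarboxylative C-acylation of the magnesium enolate of the phosphonoacetic acid (soft enolisation, malonate half-ester type) forms the C1–C2 bond under conditions that leave the methyl ketone and the methyl ester alone. C2 enters on phosphorus, so C1 and C3 stay chemically distinct.

Step 10
Reactants: 18 β-ketophosphonate
Product: 19 methyl 4,6-dimethyl-7-(2-methylbut-3-en-2-yl)-2-oxobicyclo[3.1.1]hept-3-ene-6-carboxylate (ester and alkenyl group both anti to the enone bridge)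
Conditions: K2CO3, 18-crown-6, toluene (0.01 M), 80 °C
Reagents that add atoms: none
Why: Intramolecular Horner–Wadsworth–Emmons olefination: the C2 carbanion reaches the C3 ketone through a six-membered transition state across the cis-1,3 positions of the cyclobutane, and irreversible phosphate loss pays for the extra strain. No stereocentre is created, and any remaining C4 epimer is funnelled through ketone enolisation.

Step 11
Reactants: 19 bicyclic enone ester
Product: 20 methyl 4,6-dimethyl-7-(2-methyl-3-oxobutan-2-yl)-2-oxobicyclo[3.1.1]hept-3-ene-6-carboxylate
Conditions: PdCl2 (10 mol%), CuCl (1 equiv), O2 (1 atm), DMF/H2O (7:1), rt → 40 °C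
Reagents that add atoms: water, O
Why: Tsuji–Wacker oxidation: Markovnikov hydroxypalladation of the terminal alkene gives the methyl ketone, while the conjugated trisubstituted alkene is inert. The C7 ketone is unveiled only now, so the phosphonate carbanion of step 10 never met a second ketone.

Step 12
Reactants: 20 keto ester
Product: 21 6-(hydroxymethyl)-7-(3-hydroxy-2-methylbutan-2-yl)-4,6-dimethylbicyclo[3.1.1]hept-3-en-2-ol (mixture of epimers at the two new carbinol carbons C1 and C7)
Conditions: iBu2AlH (7 equiv), CH2Cl2, −78 → 0 °C; aq. potassium sodium tartrate
Reagents that add atoms: none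
Why: Exhaustive hydride reduction, because the hindered ester cannot be taken to the aldehyde selectively beside two ketones; the enone is reduced 1,2. The configuration of the two new carbinol centres is irrelevant, since both are reoxidised.

Step 13
Reactants: 21 triol
Product: 22 4,6-dimethyl-7-(2-methyl-3-oxobutan-2-yl)-2-oxobicyclo[3.1.1]hept-3-ene-6-carbaldehyde
Conditions: Dess–Martin periodinane (4.5 equiv), NaHCO3, CH2Cl2, 0 °C → rt
Reagents that add atoms: none
Why: Buffered Dess–Martin oxidation returns the allylic alcohol to the enone, the secondary alcohol to the C7 ketone and the neopentylic primary alcohol to a non-enolisable aldehyde.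

Step 14
Reactants: 22 keto aldehyde
Product: 23 tricyclic dienedione (cage of 29 with C1 enone, C7 ketone and C8=C9 double bond)
Conditions: KOH, MeOH (0.01 M), 0 °C → rt
Reagents that add atoms: none
Why: Intramolecular aldol condensation: only C8 can enolise on the C7 ketone, the C9 aldehyde cannot enolise and is held beside C8 by the cage, and E1cB dehydration gives the cis enone of the seven-membered ring. C11 is a bridgehead, so the C1 ketone cannot enolise toward it.

Step 15
Reactants: 23 tricyclic dienedione
Product: 25 (9R)-9-hydroxy tricyclic diketone (C9 hydroxyl on the C11 side of the seven-membered ring), via C9 pinacol boronate 24 (not isolated)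
Conditions: CuCl (5 mol%), NaOtBu (10 mol%), C2-symmetric 2,3-bis(tert-butylmethylphosphino)quinoxaline (6 mol%, enantiomer that leads to (9R)-24), B2pin2 (1.2 equiv), MeOH (2 equiv), THF, 0 °C → rt; then NaBO3·4H2O, THF/H2O, rt
Reagents that add atoms: sodium perborate, [Na+].[O-]B1OO1
Why: Copper-catalysed asymmetric conjugate borylation followed by stereoretentive C–B oxidation. The copper boryl should add to the β-monosubstituted C8=C9 enone far faster than to the β,β-disubstituted bridged enone; the two faces of C9 differ only through the remote C1 and C3 ends, so the chiral bisphosphine is relied on to set C9.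

Step 16
Reactants: 25 (9R)-hydroxy diketone; 26 3-methylbut-2-enal
Product: 27 (7R,9R)-7-hydroxy-9-(3-methylbut-2-enoyloxy) tricyclic enone (C7 hydroxyl trans to the C9 ester)
Conditions: SmI2 (30 mol%), 26 (8 equiv), THF, −10 °C
Reagents that add atoms: none
Why: Evans–Tishchenko reaction: the samarium-bound hemiacetal formed at O9 delivers its hydride intramolecularly to the C7 ketone through a six-membered transition state. This sets the C7 hydroxyl anti to O9 and leaves O9 as the senecioate in the same step; the directed delivery also spares the C1 enone.

Step 17
Reactants: 27 hydroxy monoester; 28 3-methylbutanoic anhydride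
Product: 29 CNP0335239.1 ((7R,9R)-diester: C7 3-methylbutanoate, C9 3-methylbut-2-enoate)
Conditions: 28 (3 equiv), DMAP (0.5 equiv), Et3N, CH2Cl2, rt → 35 °C
Reagents that add atoms: none
Why: DMAP-catalysed acyl transfer to the remaining hindered secondary alcohol; the trans-1,3 placement of the two oxygens disfavours acyl migration.

## Compound list

1 | methyl pyruvate | COC(=O)C(C)=O | starting material
2 | 1-(triphenylphosphoranylidene)propan-2-one | CC(=O)C=P(c1ccccc1)(c1ccccc1)c1ccccc1 | starting material
3 | methyl (E)-2-methyl-4-oxopent-2-enoate | COC(=O)/C(C)=C/C(C)=O | intermediate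
4 | methyl (Z)-2-methyl-4-oxopent-2-enoate | COC(=O)/C(C)=C\C(C)=O | intermediate
5 | 2,2-dimethylbut-3-enoic acid | C=CC(C)(C)C(=O)O | starting material
6 | 2,2-dimethylbut-3-en-1-ol | C=CC(C)(C)CO | intermediate
7 | tert-butyl glycinate | CC(C)(C)OC(=O)CN | starting material
8 | 2,2-dimethylbut-3-enal | C=CC(C)(C)C=O | intermediate
9 | tert-butyl (E)-N-(2,2-dimethylbut-3-en-1-ylidene)glycinate | C=CC(C)(C)/C=N/CC(=O)OC(C)(C)C | intermediate
10 | 2-tert-butyl 3-methyl (2S,3R,4S,5R)-4-acetyl-3-methyl-5-(2-methylbut-3-en-2-yl)pyrrolidine-2,3-dicarboxylate (all-cis) | CC(C)(C)OC(=O)[C@H]1N[C@@H](C(C)(C)C=C)[C@@H](C(C)=O)[C@@]1(C)C(=O)OC | intermediate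
11 | 1,1-diazene of 10 (terminal nitrogen on the ring nitrogen) | CC(C)(C)OC(=O)[C@H]1[N+](=[N-])[C@@H](C(C)(C)C=C)[C@@H](C(C)=O)[C@@]1(C)C(=O)OC | intermediate
12 | all-cis 1-tert-butyl 2-methyl 3-acetyl-2-methyl-4-(2-methylbut-3-en-2-yl)cyclobutane-1,2-dicarboxylate | CC(C)(C)OC(=O)[C@H]1[C@@H](C(C)(C)C=C)[C@@H](C(C)=O)[C@@]1(C)C(=O)OC | intermediate
13 | C4 epimer of 12 (acetyl trans to both neighbours) | CC(C)(C)OC(=O)[C@H]1[C@@H](C(C)(C)C=C)[C@H](C(C)=O)[C@@]1(C)C(=O)OC | intermediate
14 | C4,C11-diepimer of 12 (tert-butyl ester and acetyl cis; both trans to methyl ester and C5 substituent) | CC(C)(C)OC(=O)[C@@H]1[C@@H](C(C)(C)C=C)[C@H](C(C)=O)[C@@]1(C)C(=O)OC | intermediate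
15 | 3-acetyl-2-(methoxycarbonyl)-2-methyl-4-(2-methylbut-3-en-2-yl)cyclobutane-1-carboxylic acid (configuration of 14) | OC(=O)[C@@H]1[C@@H](C(C)(C)C=C)[C@H](C(C)=O)[C@@]1(C)C(=O)OC | intermediate
16 | (diethoxyphosphoryl)acetic acid | CCOP(=O)(CC(=O)O)OCC | starting material
17 | acid chloride of 15 | ClC(=O)[C@@H]1[C@@H](C(C)(C)C=C)[C@H](C(C)=O)[C@@]1(C)C(=O)OC | intermediate
18 | cyclobutane β-ketophosphonate (C1 ketone, C2 bearing P(O)(OEt)2; configuration of 14) | CCOP(=O)(OCC)CC(=O)[C@@H]1[C@@H](C(C)(C)C=C)[C@H](C(C)=O)[C@@]1(C)C(=O)OC | intermediate
19 | methyl 4,6-dimethyl-7-(2-methylbut-3-en-2-yl)-2-oxobicyclo[3.1.1]hept-3-ene-6-carboxylate | C=CC(C)(C)[C@@H]2[C@H]3C(=O)C=C(C)[C@@H]2[C@]3(C(=O)OC)C | intermediate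
20 | methyl 4,6-dimethyl-7-(2-methyl-3-oxobutan-2-yl)-2-oxobicyclo[3.1.1]hept-3-ene-6-carboxylate | CC(=O)C(C)(C)[C@@H]2[C@H]3C(=O)C=C(C)[C@@H]2[C@]3(C(=O)OC)C | intermediate
21 | 6-(hydroxymethyl)-7-(3-hydroxy-2-methylbutan-2-yl)-4,6-dimethylbicyclo[3.1.1]hept-3-en-2-ol (epimers at the two secondary carbinols) | CC(O)C(C)(C)[C@@H]2[C@H]3C(O)C=C(C)[C@@H]2[C@]3(CO)C | intermediate
22 | 4,6-dimethyl-7-(2-methyl-3-oxobutan-2-yl)-2-oxobicyclo[3.1.1]hept-3-ene-6-carbaldehyde | CC(=O)C(C)(C)[C@@H]2[C@H]3C(=O)C=C(C)[C@@H]2[C@]3(C=O)C | intermediate
23 | tricyclic dienedione (C1 enone, C7 ketone, C8=C9) | C1=CC(=O)C(C)(C)[C@@H]2[C@H]3C(=O)C=C(C)[C@@H]2[C@]31C | intermediate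
24 | (9R)-C9 pinacol boronate of the tricyclic diketone | CC4(C)OB(OC4(C)C)[C@@H]1CC(=O)C(C)(C)[C@@H]2[C@H]3C(=O)C=C(C)[C@@H]2[C@]31C | intermediate
25 | (9R)-9-hydroxy tricyclic diketone | O[C@@H]1CC(=O)C(C)(C)[C@@H]2[C@H]3C(=O)C=C(C)[C@@H]2[C@]31C | intermediate
26 | 3-methylbut-2-enal | CC(C)=CC=O | starting material
27 | (7R,9R)-7-hydroxy-9-(3-methylbut-2-enoyloxy) tricyclic enone | CC(C)=CC(=O)O[C@@H]1C[C@@H](O)C(C)(C)[C@@H]2[C@H]3C(=O)C=C(C)[C@@H]2[C@]31C | intermediate
28 | 3-methylbutanoic anhydride | CC(C)CC(=O)OC(=O)CC(C)C | starting material
29 | CNP0335239.1 | CC(C)=CC(=O)O[C@@H]1C[C@@H](OC(=O)CC(C)C)C(C)(C)[C@@H]2[C@H]3C(=O)C=C(C)[C@@H]2[C@]31C | target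

## Step count and least certain steps

Total: 17 steps. Longest linear sequence: 15 steps (from 5 through steps 3–17; the branch from 1 through steps 1, 2 and 5–17 is equally long).

**Step 6 (key step).** The most likely failure is β-scission of the biradical across C4–C10; the strain of an all-cis tetrasubstituted ring and conjugation in both alkene fragments favour it. C5 has no stabilising group, so slow C5–N cleavage could let the diazene tautomerise to a hydrazone or dimerise. Ammonia may condense with the ketone, and nitrogen transfer may follow. Rotation before coupling would lose the C5 configuration. Fallback: from 10, the nitrogen is converted with 1-(azidosulfonyl)-2,3-dimethylimidazolium triflate into the sulfamoyl azide F1. Heating F1 in toluene triggers a Curtius-type rearrangement with loss of N2 and SO2 and generates the same diazene 11 without oxidant or ammonia, returning to the route at 12.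

**Step 5.** The glycinate carbon may bond to the less hindered C4 (wrong regiochemistry). The amine or phosphine may isomerise 4 to 3 before cycloaddition, which would invert C10 relative to C5. The aliphatic imine may react sluggishly, and face selection may be incomplete. Fallback: from 3 and 9, an exo-selective cycloaddition under univalent copper (Cu(CH3CN)4PF6, (S)-DTBM-SEGPHOS, Et3N, THF) uses the directly available E alkene and should give the C4-epimeric pyrrolidine F2. Under the conditions of step 6, F2 passes through its 1,1-diazene F3 and returns to the route at 13, which is then treated with KOtBu as in step 7.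

**Step 7.** The acetyl enolate may close onto the cis C9 ester before C4 has inverted. After C11 inverts it may close onto C1, which would give a symmetric dione and erase the absolute configuration. Protonation of the C11 enolate from the hindered face may be too slow for full equilibration. Fallback: from 13, isolated after the DBU stage, the ketone is masked (1,2-bis(trimethylsilyloxy)ethane, Me3SiOTf cat., CH2Cl2, −78 °C) as the dioxolane F4. KOtBu in tBuOH then inverts C11, the only acidic position left, to give the dioxolane F5. CF3CO2H/H2O/CH2Cl2 removes the ketal and the tert-butyl ester together and returns to the route at 15.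

**Step 10.** The phosphonate carbanion may fail to reach the C3 carbonyl, because the conformer with both groups pseudo-axial is disfavoured; intermolecular olefination would then compete. Fallback: from 15, the acid chloride 17 is made as in step 9 and acylates the magnesium enolate of allyl hydrogen malonate (MgCl2, Et3N, MeCN) to give the β-keto allyl ester F6. A Knoevenagel-type closure onto the C3 ketone (piperidine, AcOH, benzene, reflux, or TiCl4/pyridine) gives the bicyclic enone allyl ester F7. Deallylation and decarboxylation (Pd(PPh3)4, morpholine, THF, then gentle warming) return to the route at 19. C2 stays marked by the ester throughout, so reversibility cannot exchange C1 and C3.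

**Step 15.** The two faces of C9 are nearly equivalent in the substrate, so face selection rests entirely on the catalyst and may be poor. Borylation of the bridged enone and elimination of the β-hydroxy ketone during oxidation are further risks. Fallback: from 22, kinetic intramolecular aldol addition of the lithium enolate (LiN(SiMe3)2, THF, −78 °C, AcOH quench) gives 25 directly, together with its C9 epimer F8. The two are separated, and F8 is returned to 23 under the conditions of step 14; the route is rejoined at 25.

**Step 16.** The enal may be a poor hydride donor or be consumed by reductive coupling with SmI2. The hindered C9 alcohol may form the hemiacetal slowly. Retro-aldol opening of 25 on the samarium alkoxide would scramble C9. Fallback: from 25, the same reaction with 4-nitrobenzaldehyde (SmI2 cat., THF, −10 °C) gives the C9 4-nitrobenzoate with free C7 hydroxyl F9. Acylation with 28 as in step 17 gives the mixed diester F10. Selective methanolysis of the activated aryl ester (K2CO3, MeOH, 0 °C) gives the C9 alcohol C7 isovalerate F11. Esterification with 3-methylbut-2-enoic anhydride and DMAP returns to the route at 29.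

## Further compounds

F1 | step 6 | N-(azidosulfonyl) derivative of 10 (sulfamoyl azide) | CC(C)(C)OC(=O)[C@H]1N(S(=O)(=O)N=[N+]=[N-])[C@@H](C(C)(C)C=C)[C@@H](C(C)=O)[C@@]1(C)C(=O)OC
F2 | step 5 | C4 epimer of 10 (acetyl trans to the other three substituents) | CC(C)(C)OC(=O)[C@H]1N[C@@H](C(C)(C)C=C)[C@H](C(C)=O)[C@@]1(C)C(=O)OC
F3 | step 5 | 1,1-diazene of F2 | CC(C)(C)OC(=O)[C@H]1[N+](=[N-])[C@@H](C(C)(C)C=C)[C@H](C(C)=O)[C@@]1(C)C(=O)OC
F4 | step 7 | 2-methyl-1,3-dioxolane (ketal) of 13 | CC(C)(C)OC(=O)[C@H]1[C@@H](C(C)(C)C=C)[C@H](C2(C)OCCO2)[C@@]1(C)C(=O)OC
F5 | step 7 | C11 epimer of F4 (ketal of 14) | CC(C)(C)OC(=O)[C@@H]1[C@@H](C(C)(C)C=C)[C@H](C2(C)OCCO2)[C@@]1(C)C(=O)OC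
F6 | step 10 | β-keto allyl ester from 15 (C1 ketone, C2 bearing CO2-allyl) | C=CCOC(=O)CC(=O)[C@@H]1[C@@H](C(C)(C)C=C)[C@H](C(C)=O)[C@@]1(C)C(=O)OC
F7 | step 10 | 3-allyl 6-methyl 4,6-dimethyl-7-(2-methylbut-3-en-2-yl)-2-oxobicyclo[3.1.1]hept-3-ene-3,6-dicarboxylate | C=CC(C)(C)[C@@H]2[C@H]3C(=O)C(C(=O)OCC=C)=C(C)[C@@H]2[C@]3(C(=O)OC)C
F8 | step 15 | (9S)-9-hydroxy tricyclic diketone (C9 epimer of 25) | O[C@H]1CC(=O)C(C)(C)[C@@H]2[C@H]3C(=O)C=C(C)[C@@H]2[C@]31C
F9 | step 16 | (7R,9R)-7-hydroxy-9-(4-nitrobenzoyloxy) tricyclic enone | O=C(O[C@@H]1C[C@@H](O)C(C)(C)[C@@H]2[C@H]3C(=O)C=C(C)[C@@H]2[C@]31C)c5ccc([N+](=O)[O-])cc5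
F10 | step 16 | (7R,9R)-7-(3-methylbutanoyloxy)-9-(4-nitrobenzoyloxy) tricyclic enone | O=C(O[C@@H]1C[C@@H](OC(=O)CC(C)C)C(C)(C)[C@@H]2[C@H]3C(=O)C=C(C)[C@@H]2[C@]31C)c5ccc([N+](=O)[O-])cc5
F11 | step 16 | (7R,9R)-9-hydroxy-7-(3-methylbutanoyloxy) tricyclic enone | O[C@@H]1C[C@@H](OC(=O)CC(C)C)C(C)(C)[C@@H]2[C@H]3C(=O)C=C(C)[C@@H]2[C@]31C
A1 | alternative 1 | tricyclic norbornene, bridgehead tert-butyldimethylsilyl ether, endo nitro group, C9 triethylsilyl ether in the configuration required by 29 | CC(C)(C)[Si](C)(C)O[C@@]12C=C(C)[C@@H]([C@H]3[C@H]1[N+](=O)[O-])[C@@]2(C)[C@H](O[Si](CC)(CC)CC)CCC3(C)C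
A2 | alternative 1 | 1-silyloxy-3-methylcyclopentadiene carrying at its sp3 carbon a methyl group and the tether to the (E)-nitroalkene | CC(C)(C)[Si](C)(C)OC1=CC(C)=C[C@@]1(C)[C@H](O[Si](CC)(CC)CC)CCC(C)(C)/C=C/[N+](=O)[O-]
A3 | alternative 2 | tricyclic enone with C7 dioxolane and C9 methylene | C1CC4(OCCO4)C(C)(C)[C@@H]2[C@H]3C(=O)C=C(C)[C@@H]2[C@]31C
A4 | alternative 2 | meso diketone: bicyclo[4.1.1]octane with cis acetyl groups on C4 and C11, C7 dioxolane | C1CC4(OCCO4)C(C)(C)[C@@H]2[C@@H](C(C)=O)[C@@]1(C)[C@H]2C(C)=O
A5 | alternative 3 | bicyclo[4.1.1]octenone with C4 ketone, C7 enol silane, C9 silyl ether | CC(C)(C)[Si](C)(C)O[C@@H]1C=C(O[Si](C)(C)C)C(C)(C)[C@@H]2[C@@H](COCc3ccccc3)[C@@]1(C)C2=O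
A6 | alternative 3 | 3-(benzyloxymethyl)-2,4-dibromo-2-methylcyclobutan-1-one (bromide epimers) | O=C1C(Br)[C@@H](COCc2ccccc2)C1(C)Br
A7 | alternative 3 | (1E)-1-(tert-butyldimethylsilyloxy)-4-methyl-3-(trimethylsilyloxy)penta-1,3-diene | CC(C)=C(O[Si](C)(C)C)/C=C/O[Si](C)(C)C(C)(C)C
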